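## Analysis of the target

The target is a C37 butenolide carotenoid in which three rings are joined only through unsaturated carbon: ring A, a cyclohexane-1,2,4-triol (A1 the carbinol carbon carrying the (E)-vinyl link, A2 the methyl carbinol, A3 CH2, A4 the secondary carbinol, A5 CH2, A6 the gem-dimethyl carbon); ring C, a γ-ylidenebutenolide (O1, carbonyl C2, C3 with the vinyl link, C4–H, C5 with the exocyclic alkene); and ring B, a 4-hydroxy-2,6,6-trimethylcyclohexene. From C5 an eleven-carbon chain C1'–C11' runs to ring B: the (Z)-ylidene CH (C1'), an all-E tetraene with methyl groups on C2' and C9', and the C10'≡C11' alkyne. There are four stereocentres, A1 (R), A2 (R), A4 (S) and the ring B carbinol (R); the last is remote from the others and has to come from a chiral-pool compound. On ring A the two tertiary hydroxyls on A1 and A2 are trans, the oxygens on A1 and A4 are cis across the ring, and A2/A4 are 1,3-anti. The ylidene lactone and the polyene are sensitive to base, acid, light and oxygen, and the A1 carbinol is tertiary and allylic, so the carbon skeleton should be finished by a mild coupling with no protecting group left to remove. The difficulty is twofold: a contiguous pair of fully substituted carbinols beside a quaternary carbon, in a fixed relation to a third oxygen, and a conjugated chain whose six alkene geometries must be set without isomer mixtures. The strategy rests on the A1 and A4 oxygens: two cis-1,4 C–O bonds on a six-membered ring are what remains of a dioxygen bridge laid across the ends of a cyclohexa-1,3-diene (A1=A2–A3=A4), and the alkene that the bridge leaves between A2 and A3 is where the third oxygen is needed.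

## Retrosynthetic reasoning

**C3–vinyl bond (36 ⇒ 35 + 13).** The bond between C3 of ring C and the vinyl carbon is cut last. It is the one sp2–sp2 bond that separates ring A, with all three of its stereocentres, from the chromophore. The forward reaction is a Stille coupling of the α-bromo lactone 35 with the (E)-alkenylstannane 13; it keeps both alkene geometries and tolerates the free hydroxyls, so 36 is released without a deprotection.

**C3'–C4' bond (35 ⇒ 34 + 23).** The chain is cut between C3' and C4', which leaves a ring B trienyne stannane 34 and a small lactone 23 carrying two different halides. The iodide on C3' must react before the bromide on C3, which fixes the order of the two couplings.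

**C5=C1' bond (23 ⇒ 20 + 17).** The ylidene is opened to bromobutenolide 20 and iodo-enal 17. The forward reaction is a vinylogous aldol condensation that ends under thermodynamic control in the (Z)-ylidene. 20 comes from 18 by bromination and elimination; 17 comes from 14 through 16, where a syn carbometalation sets the trisubstituted (E)-alkene.

**Ring B and the outer chain (34 ⇒ 32 + 33; 32 ⇒ 31 ⇒ 30 ⇒ 29 ⇒ 27 + 28; 27 ⇒ 25 ⇒ 24).** The C5'–C6' bond is cut to dienyl iodide 32 and the two-carbon distannane 33. The C6'=C7' bond of 32 is traced to aldehyde 31 by a one-carbon iodo-olefination. The C11'–ring bond is traced to enol triflate 27 and enyne 28. The ring B carbinol is carried unchanged from 24; the methyl-bearing stereocentre of 24 is deliberately lost on enolisation.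

**Ring A oxygens (13 ⇒ 12 ⇒ 11 ⇒ 10 ⇒ 9 ⇒ 8 ⇒ 7).** The C–Sn bond of 13 is traced to terminal alkyne 12. The A4 C–H bond is traced to ketone 10, where hydride must be delivered from the face of the A2 hydroxyl. The A2 hydroxyl is traced to epoxy ketone 9 by cleavage of the A3–O bond. The epoxide is traced to enone 8, where the oxidant must arrive anti to the A1 oxygen; that oxygen is therefore silylated in 8 and free in 7.

**O–O bond (7 ⇒ 6).** The A4 carbonyl and the A1 hydroxyl of 7 are joined back into the peroxide of 6. In the forward sense a base removes the single bridgehead hydrogen and the O–O bond breaks. This is also the point where a chiral base can choose one enantiomer of the racemic peroxide.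

**A1–O and A4–O bonds (6 ⇒ 5).** Both C–O bonds are cut together. The forward reaction is a photo-oxygenation that bridges the diene termini of 5 on one face. It makes the fully substituted A1 carbinol, which is hard to reach by addition to a ketone flanked by a quaternary carbon, and fixes its cis relation to A4.

**Alkyne carbon (5 ⇒ 2 + 3 ⇒ 1).** The silylalkyne is traced to aldehyde 1 by a two-stage one-carbon homologation, with 3 capping the acetylide 4.

## Alternatives that were turned down

**Alternative 1:** Ring C is cut at C2–C3 and C2–O1, so that the lactone carbonyl comes from carbon monoxide and the ring from an open-chain (Z)-β-iodo dienone A2 that already carries ring A. In the forward step zerovalent palladium would insert into the C3–I bond of A2 and take up CO, and the acylpalladium would be captured by the dienol oxygen of the C5 ketone to give ylidenebutenolide A1.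
- For it: ring C, its carbonyl and the ylidene appear in one operation, no tin is needed at C3, and ring A is attached before the lactone exists. On step count for ring C and on avoiding the last coupling this alternative is stronger.
- Against it: the β-iodo enone of A2 can lose its Z geometry by reversible conjugate addition; the ylidene geometry depends on which dienol is acylated; and A1 stops at C4', so seven chain carbons and ring B would still have to be added by olefination on a base-sensitive lactone, followed by removal of two silyl ethers from the finished polyene.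
- Comparison: A2 presupposes a ring A piece with A1, A2 and A4 already in place and does not say how to make it, which is where the stereochemical problem lies. The chosen strategy gives up the one-step lactone; in exchange it places its uncertain transformation at step 3 on cheap material and ends with stereoretentive couplings and no deprotection.

**Alternative 2:** The C10'≡C11' alkyne is made by inserting one carbon into a cross-conjugated ketone A4, in which the ring B alkenyl group and the C9' alkenyl group flank the carbonyl. Lithiated trimethylsilyldiazomethane would add to the carbonyl, loss of silanolate and N2 would leave an alkylidene carbene, and a 1,2-shift of an alkenyl group (Colvin-type rearrangement) would give enyne acetal A3.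
- For it: no palladium, copper or enol triflate, and A3 is already at the aldehyde oxidation level, one step ahead of the alcohol 29 used here. On that point it is equal or slightly better.
- Against it: the carbonyl of A4 is shielded by the gem-dimethyl group and the ring methyl, so the bulky nucleophile adds slowly and conjugate addition competes; the carbene can insert into a C–H bond of the ring methyl groups instead of rearranging; and A4 itself needs an acylation sequence.
- Comparison: the move addresses a bond that the Sonogashira coupling of 27 with 28 forms reliably, and it leaves ring A unsolved. It spends its risk where none is needed, whereas the chosen strategy spends it on the stereotriad.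

**Alternative 3:** The chain is taken from a symmetric tetraenediyne A7, joined once to ring B to give the terminal alkyne A6, and ring C is cut at C4–C5 and O1–C5. In the forward step A6 would couple with the β C–Br bond of (E)-2,3-dibromoacrylic acid A8 under palladium and copper catalysis, and the carboxylate would then add 5-exo-dig to the new enyne to give bromide A5, which is the same compound as 35.
- For it: one step forms two bonds, ring C and the ylidene and leaves the C3 bromide ready for the last coupling; A7 can be built in both directions at once. For ring C and the chain this is clearly shorter than steps 11–14 and 20–22, and on step economy it is stronger.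
- Against it: A7 must react at one end only with 27, which is a statistical coupling or needs a protecting group; the terminal polyenyne A6 is labile; and the tandem step must select the β over the α C–Br bond of A8, 5-exo over 6-endo closure, and the Z geometry, all on a full-length polyene in the presence of copper and amine.
- Comparison: the alternative has nothing to say about ring A. The chosen strategy reaches the same bromide 35 by longer but individually predictable steps and uses its key step to set the A1/A4 relation, from which A2 and A4 follow.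

Key step: step 3

Remarks on the chemistry (assumptions):
- Which of the two pseudoenantiomeric 6'-hydroxy cinchona acetates opens the (1R,4S)-peroxide faster cannot be predicted; the route is written for 9-O-acetylcupreine, and 9-O-acetylcupreidine is used if the sense is opposite.
- Compound 6 is the racemate; its name and SMILES show the enantiomer that is carried on.
- Compounds 1, 14, 18, 24, 28 and 33 are taken as commercial.

## Route

Step 1
Reactants: 1 safranal
Product: 2 1-(2,2-dibromoethenyl)-2,6,6-trimethylcyclohexa-1,3-diene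
Conditions: CBr4, PPh3, CH2Cl2, 0 °C
Reagents that add atoms: carbon tetrabromide, BrC(Br)(Br)Br
Why: Wittig-type dibromo-olefination, the first stage of the Corey–Fuchs homologation; the ylide Ph3P=CBr2 formed in the flask condenses with the non-enolisable dienal and the ring diene is inert to it.

Step 2
Reactants: 2 1-(2,2-dibromoethenyl)-2,6,6-trimethylcyclohexa-1,3-diene; 3 chlorotrimethylsilane
Product: 5 trimethyl[(2,6,6-trimethylcyclohexa-1,3-dien-1-yl)ethynyl]silane, via lithium acetylide 4 (not isolated)
Conditions: n-BuLi (2.2 equiv), THF, −78 → 0 °C; then Me3SiCl, −78 °C → rt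
Reagents that add atoms: none
Why: Second stage of the Corey–Fuchs homologation: bromine–lithium exchange, α-elimination and a Fritsch–Buttenberg–Wiechert 1,2-shift give the alkyne, the second equivalent of base gives acetylide 4, and silylation on carbon gives 5. The silyl group makes the dienyne non-volatile and removes the acidic C–H before the base-mediated step 4.

Step 3
Reactants: 5 trimethyl[(2,6,6-trimethylcyclohexa-1,3-dien-1-yl)ethynyl]silane
Product: 6 rac-(1R,4S)-6,7,7-trimethyl-1-[(trimethylsilyl)ethynyl]-2,3-dioxabicyclo[2.2.2]oct-5-ene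
Conditions: O2, rose bengal (cat.), CH2Cl2–MeOH (9:1), white LED, −20 °C
Reagents that add atoms: dioxygen, O=O
Why: Visible-light excitation of rose bengal and energy transfer give singlet oxygen, which adds across C1 and C4 of the ring diene of 5 in a concerted suprafacial (4+2) cycloaddition; the closest known reaction type is the photo-oxygenation of cyclohexa-1,3-dienes to 2,3-dioxabicyclo[2.2.2]oct-5-enes, including 2,6,6-trimethylcyclohexa-1,3-dienes with an unsaturated carbon substituent on C1. The one ring that closes is the six-membered 1,2-dioxane; it closes by cycloaddition, both C–O bonds (A1–O and A4–O) forming in the same event on a diene that the carbocycle holds s-cis. The two new stereocentres, the alkynyl-bearing bridgehead and the CH bridgehead, are fixed relative to each other by the bridge itself, because a two-atom oxygen unit can only span one face of the ring; nothing controls the absolute sense, so 6 is racemic. The selectivity the step needs is cycloaddition over the ene reaction at the C2 methyl or the C5 methylene and over attack at the alkyne; the locked cisoid diene favours cycloaddition and the silylalkyne is electron-poor and inert to singlet oxygen. Low temperature and the absence of base keep the peroxide, which has one bridgehead hydrogen, from opening before step 4.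

Step 4
Reactants: 6 rac-(1R,4S)-6,7,7-trimethyl-1-[(trimethylsilyl)ethynyl]-2,3-dioxabicyclo[2.2.2]oct-5-ene
Product: 7 (4R)-4-hydroxy-3,5,5-trimethyl-4-[(trimethylsilyl)ethynyl]cyclohex-2-en-1-one
Conditions: 9-O-acetylcupreine (10 mol %), CH2Cl2, rt, stopped near half conversion
Reagents that add atoms: none
Why: Proposed new method: the quinuclidine nitrogen removes the single bridgehead hydrogen while the O–O bond breaks (E2-type Kornblum–DeLaMare opening) and the 6'-hydroxyl of the catalyst hydrogen-bonds the peroxide, so the two enantiomers of 6 pass through diastereomeric transition states; the closest known reaction is the cinchona-catalysed desymmetrising Kornblum–DeLaMare rearrangement of meso bicyclic endoperoxides, whose enantiotopic bridgehead hydrogens have the same local surroundings (alkene carbon on one side, methylene on the other) as the hydrogen of each enantiomer here. The quaternary carbinol is not touched, so 7 has the configuration of the (1R,4S)-peroxide, and the slow enantiomer stays as peroxide and is removed by chromatography.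

Step 5
Reactants: 7 (4R)-4-hydroxy-3,5,5-trimethyl-4-[(trimethylsilyl)ethynyl]cyclohex-2-en-1-one
Product: 8 (4R)-3,5,5-trimethyl-4-[(triethylsilyl)oxy]-4-[(trimethylsilyl)ethynyl]cyclohex-2-en-1-one
Conditions: Et3SiOTf, 2,6-lutidine, CH2Cl2, −78 → 0 °C
Reagents that add atoms: triethylsilyl trifluoromethanesulfonate, CC[Si](CC)(CC)OS(=O)(=O)C(F)(F)F
Why: Silyl triflate silylation of a hindered tertiary propargylic alcohol; 2,6-lutidine at low temperature does not enolise the enone. The bulky silyloxy group removes the hydrogen-bond donor and is what steers the epoxidation of step 6 to the opposite face.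

Step 6
Reactants: 8 (4R)-3,5,5-trimethyl-4-[(triethylsilyl)oxy]-4-[(trimethylsilyl)ethynyl]cyclohex-2-en-1-one
Product: 9 (1S,5S,6R)-5-ethynyl-4,4,6-trimethyl-5-[(triethylsilyl)oxy]-7-oxabicyclo[4.1.0]heptan-2-one
Conditions: 30% H2O2, NaOH, MeOH, 0 °C → rt
Reagents that add atoms: hydrogen peroxide, OO
Why: Weitz–Scheffer nucleophilic epoxidation: the silyloxy group on A1 stands pseudoaxial to avoid allylic strain with the A2 methyl, and hydroperoxide adds to A2 anti to that C–O bond (also the Felkin–Anh-type mode), so both new C–O bonds lie on the face of the alkynyl group and A2 is set R. Methanolic hydroxide cleaves the C(sp)–SiMe3 bond in the same flask, a standard alkynylsilane deprotection, while the hindered tertiary triethylsilyl ether is expected to stay.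

Step 7
Reactants: 9 (1S,5S,6R)-5-ethynyl-4,4,6-trimethyl-5-[(triethylsilyl)oxy]-7-oxabicyclo[4.1.0]heptan-2-one
Product: 10 (3R,4S)-4-ethynyl-3-hydroxy-3,5,5-trimethyl-4-[(triethylsilyl)oxy]cyclohexan-1-one
Conditions: SmI2, THF–MeOH, −90 °C
Reagents that add atoms: none
Why: Reductive opening of an α,β-epoxy ketone by single-electron transfer: the ketyl formed by divalent samarium expels the α C–O bond (A3–O) and methanol protonates the samarium enolate. The A2–O bond is not touched, so the tertiary carbinol keeps the configuration set in step 6.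

Step 8
Reactants: 10 (3R,4S)-4-ethynyl-3-hydroxy-3,5,5-trimethyl-4-[(triethylsilyl)oxy]cyclohexan-1-one
Product: 11 (1R,3S,6S)-6-ethynyl-1,5,5-trimethyl-6-[(triethylsilyl)oxy]cyclohexane-1,3-diol
Conditions: Me4NBH(OAc)3, MeCN–AcOH, −30 °C
Reagents that add atoms: none
Why: Evans–Saksena hydroxyl-directed reduction: the free A2 hydroxyl exchanges onto boron and delivers hydride to the A4 carbonyl from its own face, so the new hydroxyl is 1,3-anti to the A2 hydroxyl and cis to the A1 oxygen (A4 S). The reagent does not reduce ketones without such delivery, and the silylated A1 oxygen cannot compete.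

Step 9
Reactants: 11 (1R,3S,6S)-6-ethynyl-1,5,5-trimethyl-6-[(triethylsilyl)oxy]cyclohexane-1,3-diol
Product: 12 (1S,2R,4S)-1-ethynyl-2,6,6-trimethylcyclohexane-1,2,4-triol
Conditions: Bu4NF, THF, 0 °C → rt
Reagents that add atoms: none
Why: Fluoride cleavage of the tertiary triethylsilyl ether; from here on ring A carries no protecting group.

Step 10
Reactants: 12 (1S,2R,4S)-1-ethynyl-2,6,6-trimethylcyclohexane-1,2,4-triol
Product: 13 (1R,2R,4S)-2,6,6-trimethyl-1-[(E)-2-(tributylstannyl)ethenyl]cyclohexane-1,2,4-triol
Conditions: Bu3SnH, PdCl2(PPh3)2 (cat.), THF, 0 °C → rt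
Reagents that add atoms: tributyltin hydride, CCCC[SnH](CCCC)CCCC
Why: Palladium-catalysed syn hydrostannation of a terminal alkyne: hydrogen and tin add to the same side and tin goes to the terminal carbon because the other is flanked by the fully substituted carbinol, which gives the (E)-alkenylstannane. Free hydroxyls are tolerated; the change of descriptor at the ring carbon from S to R is one of substituent priority only.

Step 11
Reactants: 14 prop-2-yn-1-ol
Product: 16 (2E)-3-iodo-2-methylprop-2-en-1-ol, via alkenylalane 15 (not isolated)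
Conditions: Me3Al, Cp2ZrCl2, CH2Cl2, 0 °C → rt; then I2, THF, −30 → 0 °C
Reagents that add atoms: trimethylaluminium, C[Al](C)C; iodine, II
Why: Negishi zirconium-catalysed carboalumination: methyl and aluminium add syn across the alkyne with methyl on the internal carbon, and iodinolysis of the C–Al bond of 15 goes with retention, which fixes the (E)-geometry of the trisubstituted alkene.

Step 12
Reactants: 16 (2E)-3-iodo-2-methylprop-2-en-1-ol
Product: 17 (2E)-3-iodo-2-methylprop-2-enal
Conditions: MnO2, CH2Cl2, rt
Reagents that add atoms: none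
Why: MnO2 oxidation of a primary allylic alcohol to the enal without touching the alkenyl iodide or the alkene geometry.

Step 13
Reactants: 18 furan-2(5H)-one
Product: 20 3-bromofuran-2(5H)-one, via dibromolactone 19 (not isolated)
Conditions: Br2, CH2Cl2, reflux; then Et3N, 0 °C
Reagents that add atoms: bromine, BrBr
Why: Bromine adds across the C3=C4 bond and triethylamine removes the acidic C3 proton with loss of the C4 bromide (addition–elimination), which leaves bromine on C3 of the butenolide.

Step 14
Reactants: 20 3-bromofuran-2(5H)-one; 17 (2E)-3-iodo-2-methylprop-2-enal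
Product: 23 (5Z)-3-bromo-5-[(2E)-3-iodo-2-methylprop-2-en-1-ylidene]furan-2(5H)-one, via silyloxyfuran 21 (not isolated), via silyl aldol adduct 22 (not isolated)
Conditions: t-BuMe2SiOTf, i-Pr2NEt, CH2Cl2, −78 °C → rt; then DBU, rt
Reagents that add atoms: none
Why: One-pot vinylogous Mukaiyama aldol condensation: soft enolisation gives silyloxyfuran 21, which adds through C5 to the silyl-triflate-activated aldehyde, and DBU then removes silanol from adduct 22 by an E1cB path. The conjugated (Z)-ylidene, in which the chain avoids C4–H, is the thermodynamic product.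

Step 15
Reactants: 24 (4R,6R)-4-hydroxy-2,2,6-trimethylcyclohexan-1-one
Product: 25 (4R,6R)-4-{[tert-butyl(dimethyl)silyl]oxy}-2,2,6-trimethylcyclohexan-1-one
Conditions: t-BuMe2SiCl, imidazole, DMF, rt
Reagents that add atoms: tert-butyldimethylsilyl chloride, CC(C)(C)[Si](C)(C)Cl
Why: Standard silylation of the secondary alcohol, so that the enolate of the next step is the only anion formed.

Step 16
Reactants: 25 (4R,6R)-4-{[tert-butyl(dimethyl)silyl]oxy}-2,2,6-trimethylcyclohexan-1-one
Product: 27 (4R)-4-{[tert-butyl(dimethyl)silyl]oxy}-2,6,6-trimethylcyclohex-1-en-1-yl trifluoromethanesulfonate, via lithium enolate 26 (not isolated)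
Conditions: LDA, THF, −78 °C; then PhNTf2, −78 → 0 °C
Reagents that add atoms: N-phenylbis(trifluoromethanesulfonimide), O=S(=O)(N(c1ccccc1)S(=O)(=O)C(F)(F)F)C(F)(F)F
Why: The ketone has an α-hydrogen only on the methyl-bearing carbon, so LDA gives the single enolate 26 and O-triflation gives the tetrasubstituted enol triflate. The carbinol stereocentre is untouched and the methyl stereocentre is intentionally lost.

Step 17
Reactants: 27 (4R)-4-{[tert-butyl(dimethyl)silyl]oxy}-2,6,6-trimethylcyclohex-1-en-1-yl trifluoromethanesulfonate; 28 (2E)-3-methylpent-2-en-4-yn-1-ol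
Product: 29 (2E)-5-[(4R)-4-{[tert-butyl(dimethyl)silyl]oxy}-2,6,6-trimethylcyclohex-1-en-1-yl]-3-methylpent-2-en-4-yn-1-ol
Conditions: Pd(PPh3)4 (cat.), CuI (cat.), i-Pr2NH, DMF, rt
Reagents that add atoms: none
Why: Sonogashira coupling of an enol triflate with a terminal enyne; the (E)-alkene of 28 is not involved and keeps its geometry.

Step 18
Reactants: 29 (2E)-5-[(4R)-4-{[tert-butyl(dimethyl)silyl]oxy}-2,6,6-trimethylcyclohex-1-en-1-yl]-3-methylpent-2-en-4-yn-1-ol
Product: 30 (2E)-5-[(4R)-4-hydroxy-2,6,6-trimethylcyclohex-1-en-1-yl]-3-methylpent-2-en-4-yn-1-ol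
Conditions: Bu4NF, THF, rt
Reagents that add atoms: none
Why: Fluoride removal of the silyl ether at a robust stage, so that no deprotection is needed once the polyene is built.

Step 19
Reactants: 30 (2E)-5-[(4R)-4-hydroxy-2,6,6-trimethylcyclohex-1-en-1-yl]-3-methylpent-2-en-4-yn-1-ol
Product: 31 (2E)-5-[(4R)-4-hydroxy-2,6,6-trimethylcyclohex-1-en-1-yl]-3-methylpent-2-en-4-ynal
Conditions: MnO2, CH2Cl2, rt
Reagents that add atoms: none
Why: MnO2 oxidises only the allylic primary alcohol; the ring hydroxyl is homoallylic and is left.

Step 20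
Reactants: 31 (2E)-5-[(4R)-4-hydroxy-2,6,6-trimethylcyclohex-1-en-1-yl]-3-methylpent-2-en-4-ynal
Product: 32 (1R)-4-[(3E,5E)-6-iodo-3-methylhexa-3,5-dien-1-yn-1-yl]-3,5,5-trimethylcyclohex-3-en-1-ol
Conditions: CrCl2, CHI3, THF, 0 °C, dark
Reagents that add atoms: iodoform, IC(I)I
Why: Takai olefination: the geminal dichromium species from CHI3 and CrCl2 adds to the aldehyde and elimination gives the (E)-alkenyl iodide. Free hydroxyl groups are tolerated by divalent chromium.

Step 21
Reactants: 32 (1R)-4-[(3E,5E)-6-iodo-3-methylhexa-3,5-dien-1-yn-1-yl]-3,5,5-trimethylcyclohex-3-en-1-ol; 33 (E)-1,2-bis(tributylstannyl)ethene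
Product: 34 (1R)-3,5,5-trimethyl-4-[(3E,5E,7E)-3-methyl-8-(tributylstannyl)octa-3,5,7-trien-1-yn-1-yl]cyclohex-3-en-1-ol
Conditions: PdCl2(MeCN)2 (cat.), DMF, rt, 33 in excess
Reagents that add atoms: none
Why: Stille coupling with retention at both alkene carbons; an excess of the symmetrical distannane limits double coupling.

Step 22
Reactants: 34 (1R)-3,5,5-trimethyl-4-[(3E,5E,7E)-3-methyl-8-(tributylstannyl)octa-3,5,7-trien-1-yn-1-yl]cyclohex-3-en-1-ol; 23 (5Z)-3-bromo-5-[(2E)-3-iodo-2-methylprop-2-en-1-ylidene]furan-2(5H)-one
Product: 35 (5Z)-3-bromo-5-{(2E,4E,6E,8E)-11-[(4R)-4-hydroxy-2,6,6-trimethylcyclohex-1-en-1-yl]-2,9-dimethylundeca-2,4,6,8-tetraen-10-yn-1-ylidene}furan-2(5H)-one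
Conditions: Pd2(dba)3·CHCl3 (cat.), AsPh3, NMP, rt, dark
Reagents that add atoms: none
Why: Stille coupling that relies on the faster oxidative addition of zerovalent palladium to the alkenyl C–I bond than to the C3–Br bond of the lactone at room temperature with the weak donor AsPh3; both alkene geometries are retained.

Step 23
Reactants: 35 (5Z)-3-bromo-5-{(2E,4E,6E,8E)-11-[(4R)-4-hydroxy-2,6,6-trimethylcyclohex-1-en-1-yl]-2,9-dimethylundeca-2,4,6,8-tetraen-10-yn-1-ylidene}furan-2(5H)-one; 13 (1R,2R,4S)-2,6,6-trimethyl-1-[(E)-2-(tributylstannyl)ethenyl]cyclohexane-1,2,4-triol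
Product: 36 (5Z)-5-{(2E,4E,6E,8E)-11-[(4R)-4-hydroxy-2,6,6-trimethylcyclohex-1-en-1-yl]-2,9-dimethylundeca-2,4,6,8-tetraen-10-yn-1-ylidene}-3-{(E)-2-[(1R,2R,4S)-1,2,4-trihydroxy-2,6,6-trimethylcyclohexyl]ethenyl}furan-2(5H)-one
Conditions: Pd2(dba)3·CHCl3 (cat.), AsPh3, NMP, 40 °C, dark
Reagents that add atoms: none
Why: Stille coupling of the activated α-bromo butenolide with the (E)-alkenylstannane; geometry is retained on both partners and the four free hydroxyl groups do not interfere, so the target should be obtained without a deprotection step.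

## Compound list

1 | safranal (2,6,6-trimethylcyclohexa-1,3-diene-1-carbaldehyde) | CC1=C(C=O)C(C)(C)CC=C1 | starting material
2 | 1-(2,2-dibromoethenyl)-2,6,6-trimethylcyclohexa-1,3-diene | CC1=C(C=C(Br)Br)C(C)(C)CC=C1 | intermediate
3 | chlorotrimethylsilane | C[Si](C)(C)Cl | starting material
4 | [(2,6,6-trimethylcyclohexa-1,3-dien-1-yl)ethynyl]lithium (lithium acetylide, not isolated) | CC1=C(C#C[Li])C(C)(C)CC=C1 | intermediate
5 | trimethyl[(2,6,6-trimethylcyclohexa-1,3-dien-1-yl)ethynyl]silane | CC1=C(C#C[Si](C)(C)C)C(C)(C)CC=C1 | intermediate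
6 | rac-(1R,4S)-6,7,7-trimethyl-1-[(trimethylsilyl)ethynyl]-2,3-dioxabicyclo[2.2.2]oct-5-ene (racemate; the (1R,4S)-enantiomer is drawn) | C[Si](C)(C)C#C[C@@]1(OO2)C(C)(C)C[C@H]2C=C1C | intermediate
7 | (4R)-4-hydroxy-3,5,5-trimethyl-4-[(trimethylsilyl)ethynyl]cyclohex-2-en-1-one | C[Si](C)(C)C#C[C@@]1(O)C(C)(C)CC(=O)C=C1C | intermediate
8 | (4R)-3,5,5-trimethyl-4-[(triethylsilyl)oxy]-4-[(trimethylsilyl)ethynyl]cyclohex-2-en-1-one | C[Si](C)(C)C#C[C@@]1(O[Si](CC)(CC)CC)C(C)(C)CC(=O)C=C1C | intermediate
9 | (1S,5S,6R)-5-ethynyl-4,4,6-trimethyl-5-[(triethylsilyl)oxy]-7-oxabicyclo[4.1.0]heptan-2-one | C#C[C@@]1(O[Si](CC)(CC)CC)C(C)(C)CC(=O)[C@H]2O[C@@]12C | intermediate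
10 | (3R,4S)-4-ethynyl-3-hydroxy-3,5,5-trimethyl-4-[(triethylsilyl)oxy]cyclohexan-1-one | C#C[C@@]1(O[Si](CC)(CC)CC)C(C)(C)CC(=O)C[C@@]1(C)O | intermediate
11 | (1R,3S,6S)-6-ethynyl-1,5,5-trimethyl-6-[(triethylsilyl)oxy]cyclohexane-1,3-diol | C#C[C@@]1(O[Si](CC)(CC)CC)C(C)(C)C[C@H](O)C[C@@]1(C)O | intermediate
12 | (1S,2R,4S)-1-ethynyl-2,6,6-trimethylcyclohexane-1,2,4-triol | C#C[C@@]1(O)C(C)(C)C[C@H](O)C[C@@]1(C)O | intermediate
13 | (1R,2R,4S)-2,6,6-trimethyl-1-[(E)-2-(tributylstannyl)ethenyl]cyclohexane-1,2,4-triol | CCCC[Sn](CCCC)(CCCC)/C=C/[C@@]1(O)C(C)(C)C[C@H](O)C[C@@]1(C)O | intermediate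
14 | prop-2-yn-1-ol | C#CCO | starting material
15 | dimethylaluminium (2E)-3-(dimethylalumanyl)-2-methylprop-2-en-1-olate (alkenylalane, not isolated) | C[Al](C)/C=C(C)/CO[Al](C)C | intermediate
16 | (2E)-3-iodo-2-methylprop-2-en-1-ol | I/C=C(C)/CO | intermediate
17 | (2E)-3-iodo-2-methylprop-2-enal | I/C=C(C)/C=O | intermediate
18 | furan-2(5H)-one | O=C1OCC=C1 | starting material
19 | trans-3,4-dibromodihydrofuran-2(3H)-one (racemic, not isolated) | O=C1OC[C@H](Br)[C@H]1Br | intermediate
20 | 3-bromofuran-2(5H)-one | O=C1OCC=C1Br | intermediate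
21 | [(3-bromofuran-2-yl)oxy](tert-butyl)dimethylsilane (silyloxyfuran, not isolated) | CC(C)(C)[Si](C)(C)Oc1occc1Br | intermediate
22 | 3-bromo-5-[(2E)-1-{[tert-butyl(dimethyl)silyl]oxy}-3-iodo-2-methylprop-2-en-1-yl]furan-2(5H)-one (mixture of diastereomers, not isolated) | CC(C)(C)[Si](C)(C)OC(/C(C)=C/I)C1OC(=O)C(Br)=C1 | intermediate
23 | (5Z)-3-bromo-5-[(2E)-3-iodo-2-methylprop-2-en-1-ylidene]furan-2(5H)-one | I/C=C(C)/C=C1C=C(Br)C(=O)O/1 | intermediate
24 | (4R,6R)-4-hydroxy-2,2,6-trimethylcyclohexan-1-one (actinol) | O=C1C(C)(C)C[C@H](O)C[C@H]1C | starting material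
25 | (4R,6R)-4-{[tert-butyl(dimethyl)silyl]oxy}-2,2,6-trimethylcyclohexan-1-one | O=C1C(C)(C)C[C@H](O[Si](C)(C)C(C)(C)C)C[C@H]1C | intermediate
26 | lithium (4R)-4-{[tert-butyl(dimethyl)silyl]oxy}-2,6,6-trimethylcyclohex-1-en-1-olate (lithium enolate, not isolated) | CC1=C(O[Li])C(C)(C)C[C@H](O[Si](C)(C)C(C)(C)C)C1 | intermediate
27 | (4R)-4-{[tert-butyl(dimethyl)silyl]oxy}-2,6,6-trimethylcyclohex-1-en-1-yl trifluoromethanesulfonate | CC1=C(OS(=O)(=O)C(F)(F)F)C(C)(C)C[C@H](O[Si](C)(C)C(C)(C)C)C1 | intermediate
28 | (2E)-3-methylpent-2-en-4-yn-1-ol | C#C/C(C)=C/CO | starting material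
29 | (2E)-5-[(4R)-4-{[tert-butyl(dimethyl)silyl]oxy}-2,6,6-trimethylcyclohex-1-en-1-yl]-3-methylpent-2-en-4-yn-1-ol | CC1=C(C#C/C(C)=C/CO)C(C)(C)C[C@H](O[Si](C)(C)C(C)(C)C)C1 | intermediate
30 | (2E)-5-[(4R)-4-hydroxy-2,6,6-trimethylcyclohex-1-en-1-yl]-3-methylpent-2-en-4-yn-1-ol | CC1=C(C#C/C(C)=C/CO)C(C)(C)C[C@H](O)C1 | intermediate
31 | (2E)-5-[(4R)-4-hydroxy-2,6,6-trimethylcyclohex-1-en-1-yl]-3-methylpent-2-en-4-ynal | CC1=C(C#C/C(C)=C/C=O)C(C)(C)C[C@H](O)C1 | intermediate
32 | (1R)-4-[(3E,5E)-6-iodo-3-methylhexa-3,5-dien-1-yn-1-yl]-3,5,5-trimethylcyclohex-3-en-1-ol | CC1=C(C#C/C(C)=C/C=C/I)C(C)(C)C[C@H](O)C1 | intermediate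
33 | (E)-1,2-bis(tributylstannyl)ethene | CCCC[Sn](CCCC)(CCCC)/C=C/[Sn](CCCC)(CCCC)CCCC | starting material
34 | (1R)-3,5,5-trimethyl-4-[(3E,5E,7E)-3-methyl-8-(tributylstannyl)octa-3,5,7-trien-1-yn-1-yl]cyclohex-3-en-1-ol | CC1=C(C#C/C(C)=C/C=C/C=C/[Sn](CCCC)(CCCC)CCCC)C(C)(C)C[C@H](O)C1 | intermediate
35 | (5Z)-3-bromo-5-{(2E,4E,6E,8E)-11-[(4R)-4-hydroxy-2,6,6-trimethylcyclohex-1-en-1-yl]-2,9-dimethylundeca-2,4,6,8-tetraen-10-yn-1-ylidene}furan-2(5H)-one | CC1=C(C#C/C(C)=C/C=C/C=C/C=C(C)/C=C2C=C(Br)C(=O)O/2)C(C)(C)C[C@H](O)C1 | intermediate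
36 | (5Z)-5-{(2E,4E,6E,8E)-11-[(4R)-4-hydroxy-2,6,6-trimethylcyclohex-1-en-1-yl]-2,9-dimethylundeca-2,4,6,8-tetraen-10-yn-1-ylidene}-3-{(E)-2-[(1R,2R,4S)-1,2,4-trihydroxy-2,6,6-trimethylcyclohexyl]ethenyl}furan-2(5H)-one (CNP0163979.1) | CC1=C(C#C/C(C)=C/C=C/C=C/C=C(C)/C=C2C=C(/C=C/[C@@]3(O)C(C)(C)C[C@H](O)C[C@@]3(C)O)C(=O)O/2)C(C)(C)C[C@H](O)C1 | target

## Step count and least certain steps

Total: 23 steps. Longest linear sequence: 11 steps (steps 1–10 and 23, from safranal 1). The ring B line is 9 steps (15–23); the lactone line joins it at step 22.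

**Step 4 (enantiomer-selective peroxide opening).** The most likely failure is a low rate difference between the two enantiomers, because the gem-dimethyl and alkynyl groups change the shape of the substrate relative to the meso peroxides for which the catalyst is known; a background opening by adventitious base would erode the selection further. The fallback sets out from 6 and comes back at 7, using known chemistry. Thiourea in methanol reduces the O–O bond of racemic 6 to the racemic cis-enediol (1R,4S)-2,6,6-trimethyl-1-[(trimethylsilyl)ethynyl]cyclohex-2-ene-1,4-diol F1. A lipase (immobilised Candida antarctica lipase B, vinyl acetate, t-BuOMe) acylates the secondary allylic hydroxyl of one enantiomer only. The (1R,4S) material is collected either as unreacted diol or, if it is the fast enantiomer, as (1S,4R)-4-hydroxy-3,5,5-trimethyl-4-[(trimethylsilyl)ethynyl]cyclohex-2-en-1-yl acetate F2, which the same lipase hydrolyses in buffer. MnO2 then oxidises the allylic A4 hydroxyl of resolved F1 to give 7.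

**Step 3 (key step).** The most likely failure is hydrogen abstraction by singlet oxygen at the C2 methyl or the C5 methylene (ene reaction) outrunning cycloaddition at the hindered, fully substituted diene terminus, together with premature opening of the peroxide on handling. The fallback sets out from 5 and comes back at 6. It replaces singlet oxygen by ground-state oxygen under cation-radical catalysis (tris(4-bromophenyl)aminium hexachloroantimonate, (4-BrC6H4)3N SbCl6, CH2Cl2, −78 °C). The diene radical cation takes up O2 in a chain process that is known to convert cyclohexa-1,3-dienes into the same bicyclic peroxides and has no ene pathway, since no free singlet oxygen is present.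

**Step 6 (epoxidation face).** The most likely failure is loss of facial control, either by attack syn to the silyloxy group or through partial loss of the silyl ether, which would open a hydrogen-bond-directed syn pathway; slow addition at the hindered β-carbon is the second concern.

**Step 22 (iodide before bromide).** The most likely failure is incomplete chemoselectivity: oxidative addition also at the C3–Br bond of 23 or of the product, leading to double coupling and oligomers. The fallback sets out from 34, 17 and 20 and comes back at 35; it forms the lactone after the chain is complete, so the two halides never sit in one molecule.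
- Stille coupling of 34 with 17 gives (2E,4E,6E,8E)-11-[(4R)-4-hydroxy-2,6,6-trimethylcyclohex-1-en-1-yl]-2,9-dimethylundeca-2,4,6,8-tetraen-10-ynal F3.
- Condensation of F3 with 20 under the conditions of step 14 (excess silyl triflate, which also silylates the ring hydroxyl) passes through the bis-silylated aldol adduct 3-bromo-5-[(2E,4E,6E,8E)-1-{[tert-butyl(dimethyl)silyl]oxy}-11-[(4R)-4-{[tert-butyl(dimethyl)silyl]oxy}-2,6,6-trimethylcyclohex-1-en-1-yl]-2,9-dimethylundeca-2,4,6,8-tetraen-10-yn-1-yl]furan-2(5H)-one F4.
- DBU converts F4 into (5Z)-3-bromo-5-{(2E,4E,6E,8E)-11-[(4R)-4-{[tert-butyl(dimethyl)silyl]oxy}-2,6,6-trimethylcyclohex-1-en-1-yl]-2,9-dimethylundeca-2,4,6,8-tetraen-10-yn-1-ylidene}furan-2(5H)-one F5, and HF·pyridine in THF removes the silyl ether to give 35.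

**Step 23 (final coupling).** The most likely failure is slow transmetalation with protodestannylation of 13, and geometric isomerisation of the polyene and ylidene during prolonged contact with palladium. The fallback sets out from 12 and comes back at 36; it changes the organometallic partner from tin to boron. Copper-catalysed borylation of the terminal alkyne of 12 (B2pin2, CuCl, NaOt-Bu, PPh3, MeOH, THF) adds boron to the terminal carbon and hydrogen syn, and gives (1R,2R,4S)-2,6,6-trimethyl-1-[(E)-2-(4,4,5,5-tetramethyl-1,3,2-dioxaborolan-2-yl)ethenyl]cyclohexane-1,2,4-triol F6. Suzuki–Miyaura coupling of F6 with 35 (Pd(PPh3)4, TlOEt, THF–H2O, rt) then gives 36 under conditions that are milder toward the lactone.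

## Further compounds

F1 | step 4 | (1R,4S)-2,6,6-trimethyl-1-[(trimethylsilyl)ethynyl]cyclohex-2-ene-1,4-diol (formed as the racemate, resolved) | C[Si](C)(C)C#C[C@@]1(O)C(C)(C)C[C@H](O)C=C1C
F2 | step 4 | (1S,4R)-4-hydroxy-3,5,5-trimethyl-4-[(trimethylsilyl)ethynyl]cyclohex-2-en-1-yl acetate | C[Si](C)(C)C#C[C@@]1(O)C(C)(C)C[C@H](OC(C)=O)C=C1C
F0 | step 3 | none | none
F3 | step 22 | (2E,4E,6E,8E)-11-[(4R)-4-hydroxy-2,6,6-trimethylcyclohex-1-en-1-yl]-2,9-dimethylundeca-2,4,6,8-tetraen-10-ynal | CC1=C(C#C/C(C)=C/C=C/C=C/C=C(C)/C=O)C(C)(C)C[C@H](O)C1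
F4 | step 22 | 3-bromo-5-[(2E,4E,6E,8E)-1-{[tert-butyl(dimethyl)silyl]oxy}-11-[(4R)-4-{[tert-butyl(dimethyl)silyl]oxy}-2,6,6-trimethylcyclohex-1-en-1-yl]-2,9-dimethylundeca-2,4,6,8-tetraen-10-yn-1-yl]furan-2(5H)-one (not isolated) | CC1=C(C#C/C(C)=C/C=C/C=C/C=C(C)/C(O[Si](C)(C)C(C)(C)C)C2OC(=O)C(Br)=C2)C(C)(C)C[C@H](O[Si](C)(C)C(C)(C)C)C1
F5 | step 22 | (5Z)-3-bromo-5-{(2E,4E,6E,8E)-11-[(4R)-4-{[tert-butyl(dimethyl)silyl]oxy}-2,6,6-trimethylcyclohex-1-en-1-yl]-2,9-dimethylundeca-2,4,6,8-tetraen-10-yn-1-ylidene}furan-2(5H)-one | CC1=C(C#C/C(C)=C/C=C/C=C/C=C(C)/C=C2C=C(Br)C(=O)O/2)C(C)(C)C[C@H](O[Si](C)(C)C(C)(C)C)C1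
F6 | step 23 | (1R,2R,4S)-2,6,6-trimethyl-1-[(E)-2-(4,4,5,5-tetramethyl-1,3,2-dioxaborolan-2-yl)ethenyl]cyclohexane-1,2,4-triol | CC1(C)OB(/C=C/[C@@]2(O)C(C)(C)C[C@H](O)C[C@@]2(C)O)OC1(C)C
A1 | alternative 1 | (5Z)-5-[(2E)-4-{[tert-butyl(dimethyl)silyl]oxy}-2-methylbut-2-en-1-ylidene]-3-{(E)-2-[(1R,2R,4S)-4-{[tert-butyl(dimethyl)silyl]oxy}-1,2-dihydroxy-2,6,6-trimethylcyclohexyl]ethenyl}furan-2(5H)-one | CC(C)(C)[Si](C)(C)OC/C=C(C)/C=C1C=C(/C=C/[C@@]2(O)C(C)(C)C[C@H](O[Si](C)(C)C(C)(C)C)C[C@@]2(C)O)C(=O)O/1
A2 | alternative 1 | (1E,3Z,7E)-9-{[tert-butyl(dimethyl)silyl]oxy}-1-[(1R,2R,4S)-4-{[tert-butyl(dimethyl)silyl]oxy}-1,2-dihydroxy-2,6,6-trimethylcyclohexyl]-3-iodo-7-methylnona-1,3,7-trien-5-one | CC(C)(C)[Si](C)(C)OC/C=C(C)/CC(=O)/C=C(I)/C=C/[C@@]1(O)C(C)(C)C[C@H](O[Si](C)(C)C(C)(C)C)C[C@@]1(C)O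
A3 | alternative 2 | tert-butyl{[(1R)-4-[(3E)-5,5-dimethoxy-3-methylpent-3-en-1-yn-1-yl]-3,5,5-trimethylcyclohex-3-en-1-yl]oxy}dimethylsilane | CC1=C(C#C/C(C)=C/C(OC)OC)C(C)(C)C[C@H](O[Si](C)(C)C(C)(C)C)C1
A4 | alternative 2 | (2E)-1-[(4R)-4-{[tert-butyl(dimethyl)silyl]oxy}-2,6,6-trimethylcyclohex-1-en-1-yl]-4,4-dimethoxy-2-methylbut-2-en-1-one | CC1=C(C(=O)/C(C)=C/C(OC)OC)C(C)(C)C[C@H](O[Si](C)(C)C(C)(C)C)C1
A5 | alternative 3 | (5Z)-3-bromo-5-{(2E,4E,6E,8E)-11-[(4R)-4-hydroxy-2,6,6-trimethylcyclohex-1-en-1-yl]-2,9-dimethylundeca-2,4,6,8-tetraen-10-yn-1-ylidene}furan-2(5H)-one (identical with 35) | CC1=C(C#C/C(C)=C/C=C/C=C/C=C(C)/C=C2C=C(Br)C(=O)O/2)C(C)(C)C[C@H](O)C1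
A6 | alternative 3 | (1R)-4-[(3E,5E,7E,9E)-3,10-dimethyldodeca-3,5,7,9-tetraene-1,11-diyn-1-yl]-3,5,5-trimethylcyclohex-3-en-1-ol | CC1=C(C#C/C(C)=C/C=C/C=C/C=C(C)/C#C)C(C)(C)C[C@H](O)C1
A7 | alternative 3 | (3E,5E,7E,9E)-3,10-dimethyldodeca-3,5,7,9-tetraene-1,11-diyne | C#C/C(C)=C/C=C/C=C/C=C(C)/C#C
A8 | alternative 3 | (2E)-2,3-dibromoprop-2-enoic acid | OC(=O)/C(Br)=C\Br
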